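**Plan**
Retrosynthesis: C3–Br is traced back to C3–O; C11–C12 is cut (allylic sulfone anion plus a C5 vinyl epoxide); C5–C10 and C8–C9 are cut together (intramolecular Diels–Alder); then C5=C6 (Julia–Kocienski) and C3–C4 (aldol).
Enabling feature: ring B (C5–C10) holds the only ring alkene at C8–C9 and carries C11 on C9. This is the pattern of a [4+2] adduct that brings C11 in as an ester on the dienophile carbon C9, with ring A (C1–C5, C10) closed by the C1–C4 tether.
Forward: methyl geranate supplies C1–C3 and C9–C11; aldol and olefination complete the acyclic trienoate; one cycloaddition closes rings A and B.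
The C6–C7 alkene is then saturated and a C8=C9 alkene introduced, the side chain is attached at C11, and C3–O is turned into C3–Br.
Stereochemistry: C3 from a valine-controlled Mukaiyama aldol; C5 and C10 relayed from C3 in the cycloaddition; C3–Br by oxidation, axial reduction and Appel inversion; C13 from Sharpless epoxidation of methallyl alcohol.

Key step: step 9

Remark: labdane locants are used for all bicyclic compounds (C11 on C9, C17 = methyl on C8, C20 = methyl on C10); the N-tosyl-L-valine promoter is assumed to show its usual sense of induction for unbranched aliphatic aldehydes, and the enantiomeric promoter would be used if it did not.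

Step 1
Reactants: 1 methyl geranate
Product: 2 methyl (2E)-3-methyl-6-oxohex-2-enoate
Conditions: O3 (1 equiv), CH2Cl2, −78 °C; then Me2S, −78 → 23 °C
Reagents that add atoms: ozone, [O-][O+]=O
Why: Ozonolysis with reductive work-up should cleave only the electron-rich trisubstituted 6,7-alkene, because the conjugated 2,3-enoate reacts with ozone far more slowly.

Step 2
Reactants: 3 S-ethyl 2-methylpropanethioate
Product: 4 [1-(ethylsulfanyl)-2-methylprop-1-en-1-yl]oxy(trimethyl)silane
Conditions: LiN(i-Pr)2, THF, −78 °C; Me3SiCl, −78 → 23 °C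
Reagents that add atoms: chlorotrimethylsilane, C[Si](C)(C)Cl
Why: Kinetic enolisation of the thioester and O-silylation give the silyl ketene thioacetal, which has no geometric isomers because the enolate carbon bears two methyl groups.

Step 3
Reactants: 2 methyl (2E)-3-methyl-6-oxohex-2-enoate; 4 [1-(ethylsulfanyl)-2-methylprop-1-en-1-yl]oxy(trimethyl)silane
Product: 5 methyl (2E,6R)-8-(ethylsulfanyl)-6-hydroxy-3,7,7-trimethyl-8-oxooct-2-enoate
Conditions: N-tosyl-L-valine, BH3·THF, CH2Cl2, 0 → 23 °C; then 2 and 4, −78 °C; pH 7 buffer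
Reagents that add atoms: none
Why: In this oxazaborolidinone-promoted asymmetric Mukaiyama aldol reaction the boron-bound aldehyde is attacked on one face by the ketene thioacetal, which forms C3–C4 with its gem-dimethyl group and should set the (R)-carbinol that becomes C3.

Step 4
Reactants: 5 methyl (2E,6R)-8-(ethylsulfanyl)-6-hydroxy-3,7,7-trimethyl-8-oxooct-2-enoate
Product: 6 methyl (2E,6R)-8-(ethylsulfanyl)-3,7,7-trimethyl-8-oxo-6-[(triethylsilyl)oxy]oct-2-enoate
Conditions: Et3SiOTf, 2,6-lutidine, CH2Cl2, −78 → 0 °C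
Reagents that add atoms: triethylsilyl trifluoromethanesulfonate, CC[Si](CC)(CC)OS(=O)(=O)C(F)(F)F
Why: Silyl triflate silylation copes with the hindered neopentylic alcohol, and the triethylsilyl group is chosen because it can later be removed beside a tertiary tert-butyldimethylsilyl ether.

Step 5
Reactants: 6 methyl (2E,6R)-8-(ethylsulfanyl)-3,7,7-trimethyl-8-oxo-6-[(triethylsilyl)oxy]oct-2-enoate
Product: 7 methyl (2E,6R)-3,7,7-trimethyl-8-oxo-6-[(triethylsilyl)oxy]oct-2-enoate
Conditions: Et3SiH, Pd/C (10%), acetone, 23 °C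
Reagents that add atoms: none
Why: The Fukuyama reduction converts the thioester into the aldehyde without touching the methyl enoate or the silyl ether, and the quaternary α-carbon rules out enolisation.

Step 6
Reactants: 8 (2E)-but-2-en-1-ol; 9 1-phenyl-1H-tetrazole-5-thiol
Product: 10 5-[(2E)-but-2-en-1-ylsulfanyl]-1-phenyl-1H-tetrazole
Conditions: PPh3, diisopropyl azodicarboxylate, THF, 0 → 23 °C
Reagents that add atoms: none
Why: Mitsunobu thioetherification of the primary allylic alcohol proceeds by SN2 attack of the acidic thiol on the alkoxyphosphonium ion and keeps the (E)-alkene.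

Step 7
Reactants: 10 5-[(2E)-but-2-en-1-ylsulfanyl]-1-phenyl-1H-tetrazole
Product: 11 5-[(2E)-but-2-ene-1-sulfonyl]-1-phenyl-1H-tetrazole
Conditions: (NH4)6Mo7O24·4H2O (cat.), 30% H2O2, EtOH, 0 → 23 °C
Reagents that add atoms: hydrogen peroxide, OO
Why: Molybdate-catalysed peroxide oxidation takes the sulfide to the sulfone and leaves the unactivated disubstituted alkene alone.

Step 8
Reactants: 7 methyl (2E,6R)-3,7,7-trimethyl-8-oxo-6-[(triethylsilyl)oxy]oct-2-enoate; 11 5-[(2E)-but-2-ene-1-sulfonyl]-1-phenyl-1H-tetrazole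
Product: 12 methyl (2E,6R,8E,10E)-3,7,7-trimethyl-6-[(triethylsilyl)oxy]dodeca-2,8,10-trienoate
Conditions: KN(SiMe3)2 added to 7 + 11, DME, −60 → 23 °C
Reagents that add atoms: none
Why: In this Julia–Kocienski olefination the metalated allylic sulfone adds to the non-enolisable aldehyde and Smiles rearrangement with loss of SO2 forms C5=C6, where the quaternary neighbour should favour the (E)-alkene while the crotyl unit supplies the (E)-C7=C8 bond.

Step 9
Reactants: 12 methyl (2E,6R,8E,10E)-3,7,7-trimethyl-6-[(triethylsilyl)oxy]dodeca-2,8,10-trienoate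
Product: 13 methyl (1R,2R,4aS,6R,8aR)-2,5,5,8a-tetramethyl-6-[(triethylsilyl)oxy]-1,2,4a,5,6,7,8,8a-octahydronaphthalene-1-carboxylate
Conditions: EtAlCl2 (1.5 equiv), CH2Cl2, −20 → 23 °C
Reagents that add atoms: none
Why: EtAlCl2 binds the ester carbonyl and lowers the LUMO of the (E)-enoate, so that the C9=C10 dienophile adds across the tethered C5=C6–C7=C8 diene in a concerted, asynchronous [4+2] in which the bond from the β-carbon (C10–C5) runs ahead; the closest known reaction type is the alkylaluminium-chloride-promoted intramolecular Diels–Alder cyclisation of 2,7,9-decatrienoic esters, which gives trans-fused octalins. Ring A closes as the six-membered tether ring through C5–C10, with C1–C4 folded as a chair, and ring B closes as the new cyclohexene through C8–C9, leaving the alkene at C6–C7. C9 and C10 follow from the (E)-enoate geometry (ester and C20 methyl cis), C5 from the endo position of the complexed ester, which puts the tether exo and makes the ring fusion trans, and C8 from the (E)-geometry of the terminal diene bond. The absolute sense at C5 and C10 is relayed from C3, because the tether chair that keeps the C3 silyloxy group equatorial offers only one diene face to the dienophile. The step needs endo (trans-fusion) and diene-face selectivity: the first should be secured by Lewis-acid activation, the second by the C3 centre together with the geminal methyl groups on C4, which also bias the chain toward the coiled reactive conformation; a minor isomer would be a diastereomer and separable here.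

Step 10
Reactants: 13 methyl (1R,2R,4aS,6R,8aR)-2,5,5,8a-tetramethyl-6-[(triethylsilyl)oxy]-1,2,4a,5,6,7,8,8a-octahydronaphthalene-1-carboxylate
Product: 14 methyl (1R,2R,4aS,6R,8aR)-2,5,5,8a-tetramethyl-6-[(triethylsilyl)oxy]decahydronaphthalene-1-carboxylate
Conditions: H2 (1 atm), Pd/C, EtOAc, 23 °C
Reagents that add atoms: none
Why: Heterogeneous hydrogenation saturates the only alkene present (cis-disubstituted C6–C7) without creating a stereocentre or affecting ester and silyl ether.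

Step 11
Reactants: 14 methyl (1R,2R,4aS,6R,8aR)-2,5,5,8a-tetramethyl-6-[(triethylsilyl)oxy]decahydronaphthalene-1-carboxylate
Product: 16 methyl (4aS,6R,8aR)-2,5,5,8a-tetramethyl-6-[(triethylsilyl)oxy]-3,4,4a,5,6,7,8,8a-octahydronaphthalene-1-carboxylate, via 9-phenylselanyl ester 15 (not isolated)
Conditions: LiN(i-Pr)2, THF, −78 → 0 °C; PhSeBr, −78 °C; then 30% H2O2, pyridine, CH2Cl2, 0 → 23 °C
Reagents that add atoms: none
Why: In this enolate selenenylation and selenoxide syn-elimination the electrophile should enter C9 on the face opposite the syn-axial C17 and C20 methyl groups, cis to the only β-hydrogen (H-8), so oxidation gives the conjugated tetrasubstituted C8=C9 enoate and erases the C8 and C9 stereocentres.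

Step 12
Reactants: 16 methyl (4aS,6R,8aR)-2,5,5,8a-tetramethyl-6-[(triethylsilyl)oxy]-3,4,4a,5,6,7,8,8a-octahydronaphthalene-1-carboxylate
Product: 17 {(4aS,6R,8aR)-2,5,5,8a-tetramethyl-6-[(triethylsilyl)oxy]-3,4,4a,5,6,7,8,8a-octahydronaphthalen-1-yl}methanol
Conditions: i-Bu2AlH, CH2Cl2, −78 → 0 °C
Reagents that add atoms: none
Why: Hydride reduction of the hindered enoate gives the primary allylic alcohol (C11) by 1,2-addition, since conjugate reduction is blocked by the tetrasubstituted alkene.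

Step 13
Reactants: 17 {(4aS,6R,8aR)-2,5,5,8a-tetramethyl-6-[(triethylsilyl)oxy]-3,4,4a,5,6,7,8,8a-octahydronaphthalen-1-yl}methanol
Product: 19 (4aS,6R,8aR)-1-[(benzenesulfonyl)methyl]-2,5,5,8a-tetramethyl-6-[(triethylsilyl)oxy]-3,4,4a,5,6,7,8,8a-octahydronaphthalene, via allylic bromide 18 (not isolated)
Conditions: CBr4, PPh3, CH2Cl2, 0 °C; then PhSO2Na, DMF, 23 °C
Reagents that add atoms: sodium benzenesulfinate, [Na+].[O-]S(=O)c1ccccc1
Why: Appel bromination of the primary allylic alcohol and SN2 displacement of the bromide by the sulfur of the sulfinate give the allylic sulfone under neutral conditions that spare the silyl ether.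

Step 14
Reactants: 20 2-methylprop-2-en-1-ol
Product: 21 [(2S)-2-methyloxiran-2-yl]methanol
Conditions: Ti(Oi-Pr)4 (cat.), L-(+)-diethyl tartrate (cat.), t-BuOOH, 4 Å molecular sieves, CH2Cl2, −20 °C
Reagents that add atoms: tert-butyl hydroperoxide, CC(C)(C)OO
Why: In the Sharpless asymmetric epoxidation the L-(+)-tartrate titanium complex delivers oxygen to the alkene face that gives the (S)-epoxy alcohol, which fixes the future C13.

Step 15
Reactants: 21 [(2S)-2-methyloxiran-2-yl]methanol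
Product: 23 (2S)-2-ethenyl-2-methyloxirane, via epoxy aldehyde 22 (not isolated)
Conditions: (COCl)2, DMSO, Et3N, CH2Cl2, −78 °C; then Ph3PCH3Br, KOt-Bu, tetraglyme, 0 → 23 °C, product distilled out
Reagents that add atoms: methyltriphenylphosphonium bromide, C[P+](c1ccccc1)(c1ccccc1)c1ccccc1.[Br-]
Why: Swern oxidation and Wittig methylenation turn CH2OH into vinyl without breaking a bond at the quaternary epoxide carbon, so its geometry is kept, and the volatile aldehyde is carried on as a solution.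

Step 16
Reactants: 19 (4aS,6R,8aR)-1-[(benzenesulfonyl)methyl]-2,5,5,8a-tetramethyl-6-[(triethylsilyl)oxy]-3,4,4a,5,6,7,8,8a-octahydronaphthalene; 23 (2S)-2-ethenyl-2-methyloxirane
Product: 24 (3R)-5-(benzenesulfonyl)-3-methyl-5-{(4aS,6R,8aR)-2,5,5,8a-tetramethyl-6-[(triethylsilyl)oxy]-3,4,4a,5,6,7,8,8a-octahydronaphthalen-1-yl}pent-1-en-3-ol (both C11 epimers)
Conditions: n-BuLi, THF–DMPU, −78 °C; then 23, −78 → 0 °C
Reagents that add atoms: none
Why: In this epoxide alkylation of a sulfone-stabilised allylic carbanion the lithiated sulfone should open the 2,2-disubstituted oxirane by SN2 attack at its CH2 group, forming C11–C12 and leaving C13 untouched, while the new C11 centre is removed in the next step.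

Step 17
Reactants: 24 (3R)-5-(benzenesulfonyl)-3-methyl-5-{(4aS,6R,8aR)-2,5,5,8a-tetramethyl-6-[(triethylsilyl)oxy]-3,4,4a,5,6,7,8,8a-octahydronaphthalen-1-yl}pent-1-en-3-ol
Product: 25 (3R)-3-methyl-5-{(4aS,6R,8aR)-2,5,5,8a-tetramethyl-6-[(triethylsilyl)oxy]-3,4,4a,5,6,7,8,8a-octahydronaphthalen-1-yl}pent-1-en-3-ol
Conditions: Na/Hg (6%), Na2HPO4, MeOH–THF, −20 °C
Reagents that add atoms: none
Why: Reductive desulfonylation cleaves the allylic C–S bond by electron transfer, and protonation of the allyl anion at the less substituted C11 should keep the tetrasubstituted C8=C9 alkene.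

Step 18
Reactants: 25 (3R)-3-methyl-5-{(4aS,6R,8aR)-2,5,5,8a-tetramethyl-6-[(triethylsilyl)oxy]-3,4,4a,5,6,7,8,8a-octahydronaphthalen-1-yl}pent-1-en-3-ol
Product: 26 C13 tert-butyldimethylsilyl ether of 25
Conditions: t-BuMe2SiOTf, 2,6-lutidine, CH2Cl2, −78 → 0 °C
Reagents that add atoms: tert-butyldimethylsilyl trifluoromethanesulfonate, CC(C)(C)[Si](C)(C)OS(=O)(=O)C(F)(F)F
Why: Silyl triflate silylation protects the tertiary allylic alcohol, which would otherwise ionise or undergo allylic transposition under the later Appel conditions.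

Step 19
Reactants: 26 C13 tert-butyldimethylsilyl ether of 25
Product: 27 (2R,4aR,8aS)-5-{(3R)-3-[(tert-butyldimethylsilyl)oxy]-3-methylpent-4-en-1-yl}-1,1,4a,6-tetramethyl-1,2,3,4,4a,7,8,8a-octahydronaphthalen-2-ol
Conditions: HF·pyridine, pyridine, THF, 0 → 23 °C
Reagents that add atoms: none
Why: Fluoride desilylation is selective because a triethylsilyl ether is cleaved much faster than a tertiary tert-butyldimethylsilyl ether.

Step 20
Reactants: 27 (2R,4aR,8aS)-5-{(3R)-3-[(tert-butyldimethylsilyl)oxy]-3-methylpent-4-en-1-yl}-1,1,4a,6-tetramethyl-1,2,3,4,4a,7,8,8a-octahydronaphthalen-2-ol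
Product: 28 (4aR,8aS)-5-{(3R)-3-[(tert-butyldimethylsilyl)oxy]-3-methylpent-4-en-1-yl}-1,1,4a,6-tetramethyl-3,4,4a,7,8,8a-hexahydronaphthalen-2(1H)-one
Conditions: Dess–Martin periodinane, pyridine, CH2Cl2, 23 °C
Reagents that add atoms: none
Why: Dess–Martin oxidation of the secondary alcohol gives the C3 ketone under buffered conditions that tolerate the silyl ether and both alkenes.

Step 21
Reactants: 28 (4aR,8aS)-5-{(3R)-3-[(tert-butyldimethylsilyl)oxy]-3-methylpent-4-en-1-yl}-1,1,4a,6-tetramethyl-3,4,4a,7,8,8a-hexahydronaphthalen-2(1H)-one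
Product: 29 (2S,4aR,8aS)-5-{(3R)-3-[(tert-butyldimethylsilyl)oxy]-3-methylpent-4-en-1-yl}-1,1,4a,6-tetramethyl-1,2,3,4,4a,7,8,8a-octahydronaphthalen-2-ol
Conditions: LiBH(s-Bu)3, THF, −78 °C
Reagents that add atoms: none
Why: The bulky borohydride should deliver hydride along the equatorial trajectory of the 4,4-dimethyl-3-ketone and give the axial alcohol, anti to the C20 methyl, which is C3 inverted relative to 27.

Step 22
Reactants: 29 (2S,4aR,8aS)-5-{(3R)-3-[(tert-butyldimethylsilyl)oxy]-3-methylpent-4-en-1-yl}-1,1,4a,6-tetramethyl-1,2,3,4,4a,7,8,8a-octahydronaphthalen-2-ol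
Product: 30 tert-butyl({(3R)-5-[(4aS,6R,8aR)-6-bromo-2,5,5,8a-tetramethyl-3,4,4a,5,6,7,8,8a-octahydronaphthalen-1-yl]-3-methylpent-1-en-3-yl}oxy)dimethylsilane
Conditions: CBr4, PPh3, toluene, 23 → 60 °C
Reagents that add atoms: carbon tetrabromide, BrC(Br)(Br)Br
Why: In the Appel reaction bromide displaces the axial alkoxyphosphonium group with inversion (SN2), which returns C3 to the configuration set in step 3 with bromine equatorial, a known though demanding substitution at this neopentylic position.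

Step 23
Reactants: 30 tert-butyl({(3R)-5-[(4aS,6R,8aR)-6-bromo-2,5,5,8a-tetramethyl-3,4,4a,5,6,7,8,8a-octahydronaphthalen-1-yl]-3-methylpent-1-en-3-yl}oxy)dimethylsilane
Product: 31 (3R)-5-[(4aS,6R,8aR)-6-bromo-2,5,5,8a-tetramethyl-3,4,4a,5,6,7,8,8a-octahydronaphthalen-1-yl]-3-methylpent-1-en-3-ol
Conditions: Bu4NF, THF, 23 → 45 °C
Reagents that add atoms: none
Why: Fluoride cleavage of the silyl ether frees the tertiary allylic alcohol, and the equatorial neopentylic bromide has no anti-periplanar hydrogen and should neither eliminate nor be displaced.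

**Compound list**
1 | methyl geranate, methyl (2E)-3,7-dimethylocta-2,6-dienoate | COC(=O)/C=C(\C)CCC=C(C)C | starting material
2 | methyl (2E)-3-methyl-6-oxohex-2-enoate | COC(=O)/C=C(\C)CCC=O | intermediate
3 | S-ethyl 2-methylpropanethioate | CCSC(=O)C(C)C | starting material
4 | [1-(ethylsulfanyl)-2-methylprop-1-en-1-yl]oxy(trimethyl)silane | CCSC(O[Si](C)(C)C)=C(C)C | intermediate
5 | methyl (2E,6R)-8-(ethylsulfanyl)-6-hydroxy-3,7,7-trimethyl-8-oxooct-2-enoate | COC(=O)/C=C(\C)CC[C@@H](O)C(C)(C)C(=O)SCC | intermediate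
6 | methyl (2E,6R)-8-(ethylsulfanyl)-3,7,7-trimethyl-8-oxo-6-[(triethylsilyl)oxy]oct-2-enoate | COC(=O)/C=C(\C)CC[C@@H](O[Si](CC)(CC)CC)C(C)(C)C(=O)SCC | intermediate
7 | methyl (2E,6R)-3,7,7-trimethyl-8-oxo-6-[(triethylsilyl)oxy]oct-2-enoate | COC(=O)/C=C(\C)CC[C@@H](O[Si](CC)(CC)CC)C(C)(C)C=O | intermediate
8 | (2E)-but-2-en-1-ol | C/C=C/CO | starting material
9 | 1-phenyl-1H-tetrazole-5-thiol | Sc1nnnn1-c1ccccc1 | starting material
10 | 5-[(2E)-but-2-en-1-ylsulfanyl]-1-phenyl-1H-tetrazole | C/C=C/CSc1nnnn1-c1ccccc1 | intermediate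
11 | 5-[(2E)-but-2-ene-1-sulfonyl]-1-phenyl-1H-tetrazole | C/C=C/CS(=O)(=O)c1nnnn1-c1ccccc1 | intermediate
12 | methyl (2E,6R,8E,10E)-3,7,7-trimethyl-6-[(triethylsilyl)oxy]dodeca-2,8,10-trienoate | COC(=O)/C=C(\C)CC[C@@H](O[Si](CC)(CC)CC)C(C)(C)/C=C/C=C/C | intermediate
13 | methyl (1R,2R,4aS,6R,8aR)-2,5,5,8a-tetramethyl-6-[(triethylsilyl)oxy]-1,2,4a,5,6,7,8,8a-octahydronaphthalene-1-carboxylate (trans-fused; ester, C17, C20 and C3–O on one face, H-5, H-8 and H-9 on the other) | COC(=O)[C@@H]1[C@H](C)C=C[C@@H]2C(C)(C)[C@H](O[Si](CC)(CC)CC)CC[C@@]12C | intermediate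
14 | methyl (1R,2R,4aS,6R,8aR)-2,5,5,8a-tetramethyl-6-[(triethylsilyl)oxy]decahydronaphthalene-1-carboxylate | COC(=O)[C@@H]1[C@H](C)CC[C@@H]2C(C)(C)[C@H](O[Si](CC)(CC)CC)CC[C@@]12C | intermediate
15 | methyl (1S,2R,4aR,6R,8aR)-2,5,5,8a-tetramethyl-1-(phenylselanyl)-6-[(triethylsilyl)oxy]decahydronaphthalene-1-carboxylate (Se anti to the C20 methyl) | COC(=O)[C@]1([Se]c2ccccc2)[C@H](C)CC[C@@H]2C(C)(C)[C@H](O[Si](CC)(CC)CC)CC[C@@]12C | intermediate
16 | methyl (4aS,6R,8aR)-2,5,5,8a-tetramethyl-6-[(triethylsilyl)oxy]-3,4,4a,5,6,7,8,8a-octahydronaphthalene-1-carboxylate | COC(=O)C1=C(C)CC[C@@H]2C(C)(C)[C@H](O[Si](CC)(CC)CC)CC[C@@]12C | intermediate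
17 | {(4aS,6R,8aR)-2,5,5,8a-tetramethyl-6-[(triethylsilyl)oxy]-3,4,4a,5,6,7,8,8a-octahydronaphthalen-1-yl}methanol | OCC1=C(C)CC[C@@H]2C(C)(C)[C@H](O[Si](CC)(CC)CC)CC[C@@]12C | intermediate
18 | (4aS,6R,8aR)-1-(bromomethyl)-2,5,5,8a-tetramethyl-6-[(triethylsilyl)oxy]-3,4,4a,5,6,7,8,8a-octahydronaphthalene | BrCC1=C(C)CC[C@@H]2C(C)(C)[C@H](O[Si](CC)(CC)CC)CC[C@@]12C | intermediate
19 | (4aS,6R,8aR)-1-[(benzenesulfonyl)methyl]-2,5,5,8a-tetramethyl-6-[(triethylsilyl)oxy]-3,4,4a,5,6,7,8,8a-octahydronaphthalene | O=S(=O)(CC1=C(C)CC[C@@H]2C(C)(C)[C@H](O[Si](CC)(CC)CC)CC[C@@]12C)c1ccccc1 | intermediate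
20 | 2-methylprop-2-en-1-ol | C=C(C)CO | starting material
21 | [(2S)-2-methyloxiran-2-yl]methanol | OC[C@@]1(C)CO1 | intermediate
22 | (2R)-2-methyloxirane-2-carbaldehyde | O=C[C@@]1(C)CO1 | intermediate
23 | (2S)-2-ethenyl-2-methyloxirane | C=C[C@@]1(C)CO1 | intermediate
24 | (3R)-5-(benzenesulfonyl)-3-methyl-5-{(4aS,6R,8aR)-2,5,5,8a-tetramethyl-6-[(triethylsilyl)oxy]-3,4,4a,5,6,7,8,8a-octahydronaphthalen-1-yl}pent-1-en-3-ol (C11 epimers) | C=C[C@](C)(O)CC(S(=O)(=O)c1ccccc1)C1=C(C)CC[C@@H]2C(C)(C)[C@H](O[Si](CC)(CC)CC)CC[C@@]12C | intermediate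
25 | (3R)-3-methyl-5-{(4aS,6R,8aR)-2,5,5,8a-tetramethyl-6-[(triethylsilyl)oxy]-3,4,4a,5,6,7,8,8a-octahydronaphthalen-1-yl}pent-1-en-3-ol | C=C[C@](C)(O)CCC1=C(C)CC[C@@H]2C(C)(C)[C@H](O[Si](CC)(CC)CC)CC[C@@]12C | intermediate
26 | tert-butyl(dimethyl)[((3R)-3-methyl-5-{(4aS,6R,8aR)-2,5,5,8a-tetramethyl-6-[(triethylsilyl)oxy]-3,4,4a,5,6,7,8,8a-octahydronaphthalen-1-yl}pent-1-en-3-yl)oxy]silane | C=C[C@](C)(O[Si](C)(C)C(C)(C)C)CCC1=C(C)CC[C@@H]2C(C)(C)[C@H](O[Si](CC)(CC)CC)CC[C@@]12C | intermediate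
27 | (2R,4aR,8aS)-5-{(3R)-3-[(tert-butyldimethylsilyl)oxy]-3-methylpent-4-en-1-yl}-1,1,4a,6-tetramethyl-1,2,3,4,4a,7,8,8a-octahydronaphthalen-2-ol (equatorial OH) | C=C[C@](C)(O[Si](C)(C)C(C)(C)C)CCC1=C(C)CC[C@@H]2C(C)(C)[C@H](O)CC[C@@]12C | intermediate
28 | (4aR,8aS)-5-{(3R)-3-[(tert-butyldimethylsilyl)oxy]-3-methylpent-4-en-1-yl}-1,1,4a,6-tetramethyl-3,4,4a,7,8,8a-hexahydronaphthalen-2(1H)-one | C=C[C@](C)(O[Si](C)(C)C(C)(C)C)CCC1=C(C)CC[C@@H]2C(C)(C)C(=O)CC[C@@]12C | intermediate
29 | (2S,4aR,8aS)-5-{(3R)-3-[(tert-butyldimethylsilyl)oxy]-3-methylpent-4-en-1-yl}-1,1,4a,6-tetramethyl-1,2,3,4,4a,7,8,8a-octahydronaphthalen-2-ol (axial OH) | C=C[C@](C)(O[Si](C)(C)C(C)(C)C)CCC1=C(C)CC[C@@H]2C(C)(C)[C@@H](O)CC[C@@]12C | intermediate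
30 | tert-butyl({(3R)-5-[(4aS,6R,8aR)-6-bromo-2,5,5,8a-tetramethyl-3,4,4a,5,6,7,8,8a-octahydronaphthalen-1-yl]-3-methylpent-1-en-3-yl}oxy)dimethylsilane | C=C[C@](C)(O[Si](C)(C)C(C)(C)C)CCC1=C(C)CC[C@@H]2C(C)(C)[C@H](Br)CC[C@@]12C | intermediate
31 | (3R)-5-[(4aS,6R,8aR)-6-bromo-2,5,5,8a-tetramethyl-3,4,4a,5,6,7,8,8a-octahydronaphthalen-1-yl]-3-methylpent-1-en-3-ol | C=C[C@](C)(O)CCC1=C(C)CC[C@@H]2C(C)(C)[C@H](Br)CC[C@@]12C | target

**Step count**
Total: 23 steps. Longest linear sequence: 18 steps from methyl geranate (steps 1, 3–5, 8–13, 16–23).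

**Steps most likely to fail**

Step 9. The β-methyl enoate is a trisubstituted dienophile that must bond to a diene terminus next to a quaternary carbon, so cyclisation may be slower than Lewis-acid degradation of the diene or loss of the silyl ether. The C3 centre may also discriminate the two diene faces only moderately. The fallback keeps the same two bonds and rings but changes the activating group to an aldehyde. It sets out from 12 and returns at 13. Reduction of 12 with i-Bu2AlH gives the trienol F1, and MnO2 oxidation gives the (E)-enal F2. Cyclisation of F2 with Me2AlCl (CH2Cl2, −78 → 0 °C), where the aldehyde complex is a much stronger dienophile, should give the decalin aldehyde F3. Oxidation with NaClO2 gives the carboxylic acid F4, and methylation with trimethylsilyldiazomethane gives 13.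

Step 22. Backside attack of bromide at the neopentylic C3 is slow, so elimination toward C2 and a 1,2-methyl shift from C4 may consume the alkoxyphosphonium ion. The fallback replaces in situ phosphonium activation by an isolated sulfonate and a salt-free bromide source. It sets out from 29 and returns at 30. Treatment of 29 with NaH and 1,1'-sulfonyldiimidazole gives the axial imidazole-1-sulfonate F5. Displacement of F5 with Bu4NBr in toluene at 80 °C should give 30 with inversion.

Step 16. The hindered allylic sulfone anion may attack the vinyl terminus of the epoxide (SN2′ opening) or react through its γ-carbon (C8) instead of opening the oxirane at CH2. The fallback uses an epoxide without a vinyl group and builds the vinyl group afterwards. It sets out from 19 (with 21) and returns at 25. Etherification of 21 with NaH and 4-methoxybenzyl chloride gives the 4-methoxybenzyl glycidyl ether F6. Lithiated 19 opens F6 at its only free CH2 (BF3·OEt2 can now assist) to give the hydroxy sulfone F7. Na/Hg removes the sulfone to give the ether alcohol F8, and DDQ frees the 1,2-diol F9. SO3·pyridine/DMSO oxidation of the primary alcohol gives the α-hydroxy aldehyde F10, and Wittig methylenation with Ph3P=CH2 gives 25.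

**Further compounds**
F1 | step 9 | (2E,6R,8E,10E)-3,7,7-trimethyl-6-[(triethylsilyl)oxy]dodeca-2,8,10-trien-1-ol | OC/C=C(\C)CC[C@@H](O[Si](CC)(CC)CC)C(C)(C)/C=C/C=C/C
F2 | step 9 | (2E,6R,8E,10E)-3,7,7-trimethyl-6-[(triethylsilyl)oxy]dodeca-2,8,10-trienal | O=C/C=C(\C)CC[C@@H](O[Si](CC)(CC)CC)C(C)(C)/C=C/C=C/C
F3 | step 9 | (1R,2R,4aS,6R,8aR)-2,5,5,8a-tetramethyl-6-[(triethylsilyl)oxy]-1,2,4a,5,6,7,8,8a-octahydronaphthalene-1-carbaldehyde | O=C[C@@H]1[C@H](C)C=C[C@@H]2C(C)(C)[C@H](O[Si](CC)(CC)CC)CC[C@@]12C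
F4 | step 9 | (1R,2R,4aS,6R,8aR)-2,5,5,8a-tetramethyl-6-[(triethylsilyl)oxy]-1,2,4a,5,6,7,8,8a-octahydronaphthalene-1-carboxylic acid | OC(=O)[C@@H]1[C@H](C)C=C[C@@H]2C(C)(C)[C@H](O[Si](CC)(CC)CC)CC[C@@]12C
F5 | step 22 | (2S,4aR,8aS)-5-{(3R)-3-[(tert-butyldimethylsilyl)oxy]-3-methylpent-4-en-1-yl}-1,1,4a,6-tetramethyl-1,2,3,4,4a,7,8,8a-octahydronaphthalen-2-yl 1H-imidazole-1-sulfonate | C=C[C@](C)(O[Si](C)(C)C(C)(C)C)CCC1=C(C)CC[C@@H]2C(C)(C)[C@@H](OS(=O)(=O)n3ccnc3)CC[C@@]12C
F6 | step 16 | (2R)-2-{[(4-methoxyphenyl)methoxy]methyl}-2-methyloxirane (4-methoxybenzyl ether of 21) | COc1ccc(COC[C@@]2(C)CO2)cc1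
F7 | step 16 | (2R)-4-(benzenesulfonyl)-1-[(4-methoxyphenyl)methoxy]-2-methyl-4-{(4aS,6R,8aR)-2,5,5,8a-tetramethyl-6-[(triethylsilyl)oxy]-3,4,4a,5,6,7,8,8a-octahydronaphthalen-1-yl}butan-2-ol (C11 epimers) | COc1ccc(COC[C@](C)(O)CC(S(=O)(=O)c2ccccc2)C2=C(C)CC[C@@H]3C(C)(C)[C@H](O[Si](CC)(CC)CC)CC[C@@]23C)cc1
F8 | step 16 | (2R)-1-[(4-methoxyphenyl)methoxy]-2-methyl-4-{(4aS,6R,8aR)-2,5,5,8a-tetramethyl-6-[(triethylsilyl)oxy]-3,4,4a,5,6,7,8,8a-octahydronaphthalen-1-yl}butan-2-ol | COc1ccc(COC[C@](C)(O)CCC2=C(C)CC[C@@H]3C(C)(C)[C@H](O[Si](CC)(CC)CC)CC[C@@]23C)cc1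
F9 | step 16 | (2R)-2-methyl-4-{(4aS,6R,8aR)-2,5,5,8a-tetramethyl-6-[(triethylsilyl)oxy]-3,4,4a,5,6,7,8,8a-octahydronaphthalen-1-yl}butane-1,2-diol | OC[C@](C)(O)CCC1=C(C)CC[C@@H]2C(C)(C)[C@H](O[Si](CC)(CC)CC)CC[C@@]12C
F10 | step 16 | (2R)-2-hydroxy-2-methyl-4-{(4aS,6R,8aR)-2,5,5,8a-tetramethyl-6-[(triethylsilyl)oxy]-3,4,4a,5,6,7,8,8a-octahydronaphthalen-1-yl}butanal | O=C[C@](C)(O)CCC1=C(C)CC[C@@H]2C(C)(C)[C@H](O[Si](CC)(CC)CC)CC[C@@]12C
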